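**Retrosynthetic overview**

1. Target 7 is the achiral 35-membered lactone oxacyclopentatriacontan-2-one. Numbering used here: C1 = carbonyl carbon, C2–C34 = ring CH2 groups in order, C34 on the ring oxygen.
2. Enabling feature: C22–C23 is a plain CH2–CH2 bond between two primary carbons, insulated from the only functional group (the C1 ester) by 20 CH2 on one side and 11 CH2 on the other. Each of the two carbons can therefore be the α-carbon of a carboxylic acid, and the bond can be made with loss of two CO2 and no leftover functionality.
3. Key disconnection C22–C23: the ring is closed by an intramolecular nickel-electrocatalytic doubly decarboxylative C(sp3)–C(sp3) coupling of the acyclic bis(N-acyloxyphthalimide) of HO2C(CH2)21CO2(CH2)12CO2H.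
4. Second disconnection C1(=O)–O: the seco-diacid comes from tricosanedioic acid and benzyl-protected 13-hydroxytridecanoic acid by mono-esterification and hydrogenolysis.
5. Ring order: the 35-membered ring is the only ring and is formed in the last step.

Key step: step 5

Remark: the target has no stereocentre and no double bond, so no stereochemistry has to be set; tricosanedioic acid and 13-hydroxytridecanoic acid are taken as catalogue fatty-acid building blocks.

**Route**

Step 1
Reactants: 1 13-hydroxytridecanoic acid
Product: 2 benzyl 13-hydroxytridecanoate
Conditions: BnBr (1.1 equiv), KHCO3 (1.5 equiv), DMF, rt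
Reagents that add atoms: benzyl bromide, BrCc1ccccc1
Why: Carboxylate O-alkylation (SN2); bicarbonate deprotonates only the acid, so the primary alcohol stays free and self-esterification is avoided.

Step 2
Reactants: 2 benzyl 13-hydroxytridecanoate; 3 tricosanedioic acid (3 equiv)
Product: 4 23-{[13-(benzyloxy)-13-oxotridecyl]oxy}-23-oxotricosanoic acid
Conditions: EDC·HCl (1.2 equiv), DMAP (0.3 equiv), THF/CH2Cl2, 40 °C; excess 3 recovered
Reagents that add atoms: none
Why: Steglich esterification; the excess of the symmetrical diacid should bias the statistics towards the mono-ester, which differs clearly in polarity from diacid and diester.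

Step 3
Reactants: 4 23-{[13-(benzyloxy)-13-oxotridecyl]oxy}-23-oxotricosanoic acid
Product: 5 23-[(12-carboxydodecyl)oxy]-23-oxotricosanoic acid (seco-diacid)
Conditions: H2 (1 atm), 10 % Pd/C, THF, rt
Reagents that add atoms: none
Why: Hydrogenolysis of the benzyl ester; the internal alkyl ester and the saturated chains are inert to these conditions.

Step 4
Reactants: 5 23-[(12-carboxydodecyl)oxy]-23-oxotricosanoic acid
Product: 6 1,3-dioxoisoindolin-2-yl 23-({13-[(1,3-dioxoisoindolin-2-yl)oxy]-13-oxotridecyl}oxy)-23-oxotricosanoate (bis redox-active ester)
Conditions: N-hydroxyphthalimide (2.2 equiv), DIC (2.4 equiv), DMAP (5 mol %), CH2Cl2/THF, rt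
Reagents that add atoms: N-hydroxyphthalimide, ON1C(=O)c2ccccc2C1=O
Why: Carbodiimide-mediated active-ester formation (Steglich type) at both free acids; the internal ester is not touched and N-acyloxyphthalimides of primary acids are isolable solids.

Step 5
Reactants: 6 bis(N-acyloxyphthalimide) of the seco-diacid
Product: 7 oxacyclopentatriacontan-2-one (tetratriacontan-34-olide, target)
Conditions: NiCl2·glyme (20 mol %), 2,2′:6′,2″-terpyridine (20 mol %), AgNO3 (0.3 equiv), Mg(+)/RVC(−), undivided cell, const. current, NMP/THF, rt; 6 added by syringe pump (stationary conc. ca. 1 mM); 1 M HCl work-up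
Reagents that add atoms: none
Why: Proposed new method: cathodically generated low-valent Ni(terpyridine) reduces one N-acyloxyphthalimide of 6 by single-electron transfer, the radical anion fragments to phthalimide anion, CO2 and a primary alkyl radical that nickel captures as a persistent alkylnickel, and this species activates the second, tethered N-acyloxyphthalimide in the same way so that reductive elimination from the resulting dialkylnickel(III) forms the C22–C23 bond. The closest known reaction type is the intermolecular nickel-electrocatalytic doubly decarboxylative C(sp3)–C(sp3) coupling of two redox-active esters, which works for primary–primary pairs and tolerates esters, and behind it the Kolbe dimerisation; only the intramolecular, ring-forming use is new. The one ring is closed end to end as a strain-free 35-membered macrocycle by reductive elimination from a 36-membered nickelacycle, so the closure is limited by entropy and not by geometry. No stereocentre is created. The step needs ring closure to win over chain-to-chain coupling, and this should be secured by syringe-pump addition that keeps 6 dilute while the catalyst stays at its normal concentration, because the metal-bound chain end can wait for its own second end instead of needing a second free radical at the same instant as in a Kolbe electrolysis. It also needs coupling to win over protodecarboxylation and β-hydride elimination, which is favoured by two identical unhindered primary alkyl termini without β-heteroatoms and by the fact that the only other functional group, the C1 ester, lies 20 and 11 methylene groups away from the reacting carbons and is inert at the cathode.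

**Compound list**

1 | 13-hydroxytridecanoic acid | OCCCCCCCCCCCCC(=O)O | starting material
2 | benzyl 13-hydroxytridecanoate | OCCCCCCCCCCCCC(=O)OCc1ccccc1 | intermediate
3 | tricosanedioic acid | OC(=O)CCCCCCCCCCCCCCCCCCCCCC(=O)O | starting material
4 | 23-{[13-(benzyloxy)-13-oxotridecyl]oxy}-23-oxotricosanoic acid | OC(=O)CCCCCCCCCCCCCCCCCCCCCC(=O)OCCCCCCCCCCCCC(=O)OCc1ccccc1 | intermediate
5 | 23-[(12-carboxydodecyl)oxy]-23-oxotricosanoic acid | OC(=O)CCCCCCCCCCCCCCCCCCCCCC(=O)OCCCCCCCCCCCCC(=O)O | intermediate
6 | 1,3-dioxoisoindolin-2-yl 23-({13-[(1,3-dioxoisoindolin-2-yl)oxy]-13-oxotridecyl}oxy)-23-oxotricosanoate | O=C1c2ccccc2C(=O)N1OC(=O)CCCCCCCCCCCCCCCCCCCCCC(=O)OCCCCCCCCCCCCC(=O)ON1C(=O)c2ccccc2C1=O | intermediate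
7 | oxacyclopentatriacontan-2-one (tetratriacontan-34-olide) | O=C1CCCCCCCCCCCCCCCCCCCCCCCCCCCCCCCCCO1 | target

**Step count and risks**

Total step count: 5. Longest linear sequence: 5 steps (1 → 2 → 4 → 5 → 6 → 7).

Steps most likely to fail:

1. Step 5 (proposed new method). The chain ends of different molecules may couple (oligomerisation), or the first alkylnickel or alkyl radical may be quenched by hydrogen-atom transfer or β-hydride elimination before the second end is activated. The fallback uses known chemistry: it makes the same C22–C23 bond between two molecules and closes the ring at the ester instead. It sets out from 1 and 3 and comes back at 7. Acetylation of 1 (Ac2O, pyridine) should give 13-acetoxytridecanoic acid F1. Partial Fischer esterification of 3 (MeOH, cat. H2SO4, with recycling of diacid and diester) should give the half ester 23-methoxy-23-oxotricosanoic acid F2. Mixed Kolbe electrolysis of F2 with an excess of F1 (Pt electrodes, NaOMe (5 mol %), MeOH, 45–50 °C) should give methyl 34-acetoxytetratriacontanoate F3, separable from the two symmetrical dimers. Saponification (KOH, EtOH/H2O, reflux; then HCl) should give 34-hydroxytetratriacontanoic acid F4. Yamaguchi macrolactonisation (2,4,6-trichlorobenzoyl chloride, Et3N, THF; slow addition to DMAP in refluxing toluene) then returns to the route at 7.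

2. Step 2. Double acylation of the diacid and build-up of oligomeric anhydrides, made worse by the low solubility of the long-chain diacid, may erode the mono-ester. The fallback avoids all statistics; it sets out from 2 and comes back at 4. Esterification of 2 with commercial tricos-22-enoic acid (EDC·HCl, DMAP, CH2Cl2, 1:1) should give benzyl 13-(tricos-22-enoyloxy)tridecanoate F5. Anti-Markovnikov hydroboration–oxidation (9-BBN, THF; then NaBO3·4H2O) should give benzyl 13-[(23-hydroxytricosanoyl)oxy]tridecanoate F6. Oxidation of the primary alcohol to the acid (TEMPO, PhI(OAc)2, MeCN/CH2Cl2/H2O) rejoins the route at 4.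

3. Step 4. Activation of the second acid may stay incomplete, the O-acylisourea may rearrange to N-acylurea, and an active ester may be lost by hydrolysis during chromatography. The fallback changes the mode of activation; it sets out from 5 and comes back at 6. Oxalyl chloride with catalytic DMF (CH2Cl2, rt) should give 13-chloro-13-oxotridecyl 23-chloro-23-oxotricosanoate F7. F7 acylates N-hydroxyphthalimide (Et3N, CH2Cl2, 0 °C), and 6 is then isolated by crystallisation without chromatography.

**Further compounds**

F1 | step 5 | 13-acetoxytridecanoic acid | CC(=O)OCCCCCCCCCCCCC(=O)O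
F2 | step 5 | 23-methoxy-23-oxotricosanoic acid | COC(=O)CCCCCCCCCCCCCCCCCCCCCC(=O)O
F3 | step 5 | methyl 34-acetoxytetratriacontanoate | CC(=O)OCCCCCCCCCCCCCCCCCCCCCCCCCCCCCCCCCC(=O)OC
F4 | step 5 | 34-hydroxytetratriacontanoic acid | OCCCCCCCCCCCCCCCCCCCCCCCCCCCCCCCCCC(=O)O
F5 | step 2 | benzyl 13-(tricos-22-enoyloxy)tridecanoate | C=CCCCCCCCCCCCCCCCCCCCCC(=O)OCCCCCCCCCCCCC(=O)OCc1ccccc1
F6 | step 2 | benzyl 13-[(23-hydroxytricosanoyl)oxy]tridecanoate | OCCCCCCCCCCCCCCCCCCCCCCC(=O)OCCCCCCCCCCCCC(=O)OCc1ccccc1
F7 | step 4 | 13-chloro-13-oxotridecyl 23-chloro-23-oxotricosanoate | ClC(=O)CCCCCCCCCCCCCCCCCCCCCC(=O)OCCCCCCCCCCCCC(=O)Cl
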